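**Strategy.** Ring C of the target is a benzene with oxygen on C1–C5 and its only hydrogen on C6; C1 carries the ring B ether oxygen and C2 the ring D ether oxygen. The route cuts the C1–C2 bond: C2–C5 come from the four carbons of dimethyl squarate, and C6–C1 from an (E)-2-aryloxyvinyl unit that already holds ring B. One thermolysis of the resulting 4-(2-aryloxyvinyl)-2,3,4-trimethoxycyclobutenone opens the four-membered ring and closes ring C, giving a pentaoxygenated phenol whose single free hydroxyl sits at C2, ready for the ring D–E ether. Rings D–E and A are then attached by copper-catalysed etherifications, and all methyl ethers are cleaved in the last step.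

Key step: step 7

Remark: rings are lettered A–E along the chain (A = 2,4,6-trihydroxyphenoxy end, E = 3,4,5-trihydroxyphenoxy end); ring C is numbered C1 (O–ring B), C2 (O–ring D), C3–C5 (OH), C6 (H); the target has no stereocentre.

Step 1
Reactants: 1 3-hydroxy-4,5-dimethoxybenzaldehyde; 2 trichloroethylene
Product: 4 3-{[(E)-1,2-dichloroethenyl]oxy}-4,5-dimethoxybenzaldehyde, via dichloroacetylene 3 (not isolated)
Conditions: K2CO3, DMF, 70 °C
Reagents that add atoms: none
Why: Carbonate dehydrochlorinates trichloroethylene to dichloroacetylene 3, to which the phenoxide adds anti (elimination–addition O-vinylation of a phenol), so the (E)-dichlorovinyl ether should form beside the non-enolisable aldehyde; this group serves both as the protecting group of that oxygen and as the latent alkyne, so no separate protection is needed.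

Step 2
Reactants: 4 3-{[(E)-1,2-dichloroethenyl]oxy}-4,5-dimethoxybenzaldehyde
Product: 6 3-{[(E)-1,2-dichloroethenyl]oxy}-4,5-dimethoxyphenol, via aryl formate 5 (not isolated)
Conditions: mCPBA (1.3 equiv), CH2Cl2, 0 °C to rt; then Et3N, MeOH, rt
Reagents that add atoms: mCPBA (3-chloroperoxybenzoic acid), OOC(=O)c1cccc(Cl)c1
Why: Dakin-type Baeyer–Villiger oxidation, in which the aryl group activated by the para methoxy group migrates to give formate 5, which methanol/triethylamine cleaves; the doubly chlorinated enol ether is electron-poor and should resist the electrophilic peracid.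

Step 3
Reactants: 6 3-{[(E)-1,2-dichloroethenyl]oxy}-4,5-dimethoxyphenol
Product: 7 5-(benzyloxy)-1-{[(E)-1,2-dichloroethenyl]oxy}-2,3-dimethoxybenzene
Conditions: BnBr, K2CO3, DMF, rt
Reagents that add atoms: benzyl bromide, BrCc1ccccc1
Why: Williamson ether synthesis on an unhindered phenoxide; the dichlorovinyl ether was itself formed under hotter carbonate/DMF conditions and is inert here.

Step 4
Reactants: 7 5-(benzyloxy)-1-{[(E)-1,2-dichloroethenyl]oxy}-2,3-dimethoxybenzene
Product: 10 5-(benzyloxy)-1-(ethynyloxy)-2,3-dimethoxybenzene, via chloroalkynyl ether 8 (not isolated), via lithium acetylide 9 (not isolated)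
Conditions: n-BuLi (2.2 equiv), THF, −78 to −40 °C; then MeOH, −78 °C; cold work-up, used at once
Reagents that add atoms: none
Why: Vinylic deprotonation with loss of LiCl gives chloroalkyne 8, chlorine–lithium exchange with the second equivalent gives acetylide 9, and protonation releases the terminal ynol ether (the established dichlorovinyl ether to alkynyl ether conversion); benzyl and methyl aryl ethers tolerate n-BuLi at this temperature.

Step 5
Reactants: 10 5-(benzyloxy)-1-(ethynyloxy)-2,3-dimethoxybenzene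
Product: 12 5-(benzyloxy)-1-{[(E)-2-iodoethenyl]oxy}-2,3-dimethoxybenzene, via alkenylzirconocene 11 (not isolated)
Conditions: Cp2Zr(H)Cl (1.3 equiv), THF, rt; then I2, 0 °C, dark
Reagents that add atoms: iodine, II
Why: Hydrozirconation of the terminal ynol ether is a syn addition that places zirconium on the terminal carbon, and iodinolysis of the C–Zr bond with retention should give the E-configured 2-aryloxyvinyl iodide.

Step 6
Reactants: 12 5-(benzyloxy)-1-{[(E)-2-iodoethenyl]oxy}-2,3-dimethoxybenzene; 13 dimethyl squarate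
Product: 16 racemic (E)-4-{2-[5-(benzyloxy)-2,3-dimethoxyphenoxy]ethenyl}-2,3,4-trimethoxycyclobut-2-en-1-one, via vinyllithium 14 (not isolated), via lithium alkoxide 15 (not isolated)
Conditions: t-BuLi (2 equiv), Et2O, −78 °C; then 13, THF, −78 °C; then MeOTf, −78 to 0 °C
Reagents that add atoms: methyl triflate, COS(=O)(=O)C(F)(F)F
Why: Iodine–lithium exchange with retention gives vinyllithium 14, 1,2-addition to one of the two equivalent squarate carbonyl groups gives alkoxide 15, and O-methylation with MeOTf caps it; the new quaternary carbon C4 forms as a racemate, which needs no control because step 7 destroys it.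

Step 7
Reactants: 16 racemic (E)-4-{2-[5-(benzyloxy)-2,3-dimethoxyphenoxy]ethenyl}-2,3,4-trimethoxycyclobut-2-en-1-one
Product: 19 6-[5-(benzyloxy)-2,3-dimethoxyphenoxy]-2,3,4-trimethoxyphenol, via dienylketene 17 (not isolated), via cyclohexadienone 18 (not isolated)
Conditions: degassed toluene, 110 °C
Reagents that add atoms: none
Why: Heat breaks the C1–C4 bond of the cyclobutenone in a conrotatory 4π electrocyclic opening to dienylketene 17, whose ketene carbon (future C2 of ring C) then bonds to the aryloxy-bearing vinyl carbon (future C1) in a 6π electrocyclisation to give cyclohexa-2,4-dienone 18, and enolisation of 18 gives phenol 19. The closest known reaction type is the thermal ring expansion of 4-alkenyl-4-alkoxycyclobutenones made from squaric esters into highly oxygenated phenols (Moore-type rearrangement). Ring C is closed by disrotatory 6π electrocyclic closure of the (Z)-dienylketene, forming a six-membered carbocycle by one C–C bond between the triene termini. No stereocentre results, because the racemic C4 centre of 16 becomes sp2 on ring opening and the sp3 carbon of 18 is lost on aromatisation. The step needs the vinyl group to rotate inward, which the outward-rotating C4 methoxy donor secures (torquoselectivity), and the unhindered E enol ether terminus allows the closure. The three squarate methoxy groups, the former carbonyl oxygen and the enol ether oxygen end on five adjacent ring carbons, with the former carbonyl oxygen as the one unprotected hydroxyl at C2.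

Step 8
Reactants: 20 4-bromo-2,6-dimethoxyphenol; 21 (3,4,5-trimethoxyphenyl)boronic acid
Product: 22 5-bromo-1,3-dimethoxy-2-(3,4,5-trimethoxyphenoxy)benzene
Conditions: Cu(OAc)2 (0.2 equiv), pyridine, 4 Å MS, CH2Cl2, dry air, rt
Reagents that add atoms: none
Why: Chan–Lam oxidative O-arylation at room temperature; the boronic acid has no ortho substituent, 2,6-disubstituted phenols are accepted, and the aryl bromide is untouched under these conditions.

Step 9
Reactants: 19 6-[5-(benzyloxy)-2,3-dimethoxyphenoxy]-2,3,4-trimethoxyphenol; 22 5-bromo-1,3-dimethoxy-2-(3,4,5-trimethoxyphenoxy)benzene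
Product: 23 1-[3,5-dimethoxy-4-(3,4,5-trimethoxyphenoxy)phenoxy]-6-[5-(benzyloxy)-2,3-dimethoxyphenoxy]-2,3,4-trimethoxybenzene
Conditions: CuI (cat.), picolinic acid, K3PO4, DMSO, 90 °C, argon; 22 in excess
Reagents that add atoms: none
Why: Ullmann diaryl ether synthesis; the picolinate-ligated copper phenoxide of the 2,6-disubstituted phenol couples with an aryl bromide that has hydrogen at both ortho positions, a pairing this ligand system is known to handle, and benzyl and methyl ethers are inert.

Step 10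
Reactants: 23 1-[3,5-dimethoxy-4-(3,4,5-trimethoxyphenoxy)phenoxy]-6-[5-(benzyloxy)-2,3-dimethoxyphenoxy]-2,3,4-trimethoxybenzene
Product: 24 3-{2-[3,5-dimethoxy-4-(3,4,5-trimethoxyphenoxy)phenoxy]-3,4,5-trimethoxyphenoxy}-4,5-dimethoxyphenol
Conditions: H2 (1 atm), Pd/C, EtOAc–MeOH, rt
Reagents that add atoms: none
Why: Catalytic hydrogenolysis of the single benzyl ether; diaryl and methyl aryl ethers are not cleaved.

Step 11
Reactants: 24 3-{2-[3,5-dimethoxy-4-(3,4,5-trimethoxyphenoxy)phenoxy]-3,4,5-trimethoxyphenoxy}-4,5-dimethoxyphenol; 25 2-iodo-1,3,5-trimethoxybenzene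
Product: 26 1-[3,5-dimethoxy-4-(3,4,5-trimethoxyphenoxy)phenoxy]-6-[2,3-dimethoxy-5-(2,4,6-trimethoxyphenoxy)phenoxy]-2,3,4-trimethoxybenzene
Conditions: CuI (cat.), picolinic acid, K3PO4, DMSO, 100 °C, argon; 25 in excess
Reagents that add atoms: none
Why: Ullmann diaryl ether synthesis in which the phenol is unhindered (hydrogen at both ortho positions), which should offset the two ortho methoxy groups of the aryl iodide; polymethoxylated aryl halides and phenols are the classical substrates of this coupling.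

Step 12
Reactants: 26 1-[3,5-dimethoxy-4-(3,4,5-trimethoxyphenoxy)phenoxy]-6-[2,3-dimethoxy-5-(2,4,6-trimethoxyphenoxy)phenoxy]-2,3,4-trimethoxybenzene
Product: 27 4-[3,5-dihydroxy-4-(3,4,5-trihydroxyphenoxy)phenoxy]-5-[2,3-dihydroxy-5-(2,4,6-trihydroxyphenoxy)phenoxy]benzene-1,2,3-triol
Conditions: BBr3 (excess), CH2Cl2, −78 °C to rt; then MeOH, H2O, 0 °C; work-up and chromatography under argon
Reagents that add atoms: none
Why: Lewis-acid O-demethylation, in which boron coordinates each methoxy oxygen and bromide removes the methyl group by SN2; the four diaryl ether bonds have no sp3 carbon and should survive, and hydrolysis of the B–O bonds on work-up should release the thirteen hydroxyl groups.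

**Compound list**

1 | 3-hydroxy-4,5-dimethoxybenzaldehyde | COc1cc(C=O)cc(O)c1OC | starting material
2 | trichloroethylene | ClC=C(Cl)Cl | starting material
3 | dichloroacetylene (formed in the flask, not isolated) | ClC#CCl | intermediate
4 | 3-{[(E)-1,2-dichloroethenyl]oxy}-4,5-dimethoxybenzaldehyde | COc1cc(C=O)cc(O/C(Cl)=C\Cl)c1OC | intermediate
5 | 3-{[(E)-1,2-dichloroethenyl]oxy}-4,5-dimethoxyphenyl formate (not isolated) | COc1cc(OC=O)cc(O/C(Cl)=C\Cl)c1OC | intermediate
6 | 3-{[(E)-1,2-dichloroethenyl]oxy}-4,5-dimethoxyphenol | COc1cc(O)cc(O/C(Cl)=C\Cl)c1OC | intermediate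
7 | 5-(benzyloxy)-1-{[(E)-1,2-dichloroethenyl]oxy}-2,3-dimethoxybenzene | COc1cc(OCc2ccccc2)cc(O/C(Cl)=C\Cl)c1OC | intermediate
8 | 5-(benzyloxy)-1-[(chloroethynyl)oxy]-2,3-dimethoxybenzene (not isolated) | COc1cc(OCc2ccccc2)cc(OC#CCl)c1OC | intermediate
9 | lithium [5-(benzyloxy)-2,3-dimethoxyphenoxy]ethynide (not isolated) | COc1cc(OCc2ccccc2)cc(OC#C[Li])c1OC | intermediate
10 | 5-(benzyloxy)-1-(ethynyloxy)-2,3-dimethoxybenzene | COc1cc(OCc2ccccc2)cc(OC#C)c1OC | intermediate
11 | chlorobis(cyclopentadienyl){(E)-2-[5-(benzyloxy)-2,3-dimethoxyphenoxy]ethenyl}zirconium (not isolated) | COc1cc(OCc2ccccc2)cc(O/C=C/[Zr+2]Cl)c1OC.c1cc[cH-]c1.c1cc[cH-]c1 | intermediate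
12 | 5-(benzyloxy)-1-{[(E)-2-iodoethenyl]oxy}-2,3-dimethoxybenzene | COc1cc(OCc2ccccc2)cc(O/C=C/I)c1OC | intermediate
13 | dimethyl squarate (3,4-dimethoxycyclobut-3-ene-1,2-dione) | COC1=C(OC)C(=O)C1=O | starting material
14 | (E)-2-[5-(benzyloxy)-2,3-dimethoxyphenoxy]ethenyllithium (not isolated) | COc1cc(OCc2ccccc2)cc(O/C=C/[Li])c1OC | intermediate
15 | racemic lithium 1-{(E)-2-[5-(benzyloxy)-2,3-dimethoxyphenoxy]ethenyl}-2,3-dimethoxy-4-oxocyclobut-2-en-1-olate (not isolated) | COC1=C(OC)C([O-])(/C=C/Oc2cc(OCc3ccccc3)cc(OC)c2OC)C1=O.[Li+] | intermediate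
16 | racemic (E)-4-{2-[5-(benzyloxy)-2,3-dimethoxyphenoxy]ethenyl}-2,3,4-trimethoxycyclobut-2-en-1-one | COC1=C(OC)C(OC)(/C=C/Oc2cc(OCc3ccccc3)cc(OC)c2OC)C1=O | intermediate
17 | (3Z,5E)-6-[5-(benzyloxy)-2,3-dimethoxyphenoxy]-2,3,4-trimethoxyhexa-1,3,5-trien-1-one (not isolated) | O=C=C(OC)/C(OC)=C(OC)\C=C\Oc1cc(OCc2ccccc2)cc(OC)c1OC | intermediate
18 | racemic 6-[5-(benzyloxy)-2,3-dimethoxyphenoxy]-2,3,4-trimethoxycyclohexa-2,4-dien-1-one (not isolated) | COC1=CC(Oc2cc(OCc3ccccc3)cc(OC)c2OC)C(=O)C(OC)=C1OC | intermediate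
19 | 6-[5-(benzyloxy)-2,3-dimethoxyphenoxy]-2,3,4-trimethoxyphenol | COc1cc(Oc2cc(OCc3ccccc3)cc(OC)c2OC)c(O)c(OC)c1OC | intermediate
20 | 4-bromo-2,6-dimethoxyphenol | COc1cc(Br)cc(OC)c1O | starting material
21 | (3,4,5-trimethoxyphenyl)boronic acid | COc1cc(B(O)O)cc(OC)c1OC | starting material
22 | 5-bromo-1,3-dimethoxy-2-(3,4,5-trimethoxyphenoxy)benzene | COc1cc(Br)cc(OC)c1Oc1cc(OC)c(OC)c(OC)c1 | intermediate
23 | 1-[3,5-dimethoxy-4-(3,4,5-trimethoxyphenoxy)phenoxy]-6-[5-(benzyloxy)-2,3-dimethoxyphenoxy]-2,3,4-trimethoxybenzene | COc1cc(Oc2cc(OCc3ccccc3)cc(OC)c2OC)c(Oc2cc(OC)c(Oc3cc(OC)c(OC)c(OC)c3)c(OC)c2)c(OC)c1OC | intermediate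
24 | 3-{2-[3,5-dimethoxy-4-(3,4,5-trimethoxyphenoxy)phenoxy]-3,4,5-trimethoxyphenoxy}-4,5-dimethoxyphenol | COc1cc(Oc2cc(O)cc(OC)c2OC)c(Oc2cc(OC)c(Oc3cc(OC)c(OC)c(OC)c3)c(OC)c2)c(OC)c1OC | intermediate
25 | 2-iodo-1,3,5-trimethoxybenzene | COc1cc(OC)c(I)c(OC)c1 | starting material
26 | 1-[3,5-dimethoxy-4-(3,4,5-trimethoxyphenoxy)phenoxy]-6-[2,3-dimethoxy-5-(2,4,6-trimethoxyphenoxy)phenoxy]-2,3,4-trimethoxybenzene (tridecamethyl ether of 27) | COc1cc(OC)c(Oc2cc(OC)c(OC)c(Oc3cc(OC)c(OC)c(OC)c3Oc3cc(OC)c(Oc4cc(OC)c(OC)c(OC)c4)c(OC)c3)c2)c(OC)c1 | intermediate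
27 | 4-[3,5-dihydroxy-4-(3,4,5-trihydroxyphenoxy)phenoxy]-5-[2,3-dihydroxy-5-(2,4,6-trihydroxyphenoxy)phenoxy]benzene-1,2,3-triol (CNP0228612.0) | Oc1cc(O)c(Oc2cc(O)c(O)c(Oc3cc(O)c(O)c(O)c3Oc3cc(O)c(Oc4cc(O)c(O)c(O)c4)c(O)c3)c2)c(O)c1 | target

**Step count.** Total: 12 steps. Longest linear sequence: 11 steps (steps 1–7 and 9–12, from 1 to 27); step 8 is a one-step side branch.

**Steps most likely to fail**

Step 6. The β-aryloxyvinyllithium may expel lithium aryloxide (β-elimination to acetylene) before it reaches the squarate, and the alkoxide may be methylated incompletely. The fallback sets out from 7 and comes back at 19, and avoids any vinyllithium. Compound 7 is treated with n-BuLi as in step 4, but acetylide 9 is not quenched. It is added at −78 °C to 13 to give the lithium alkoxide of the alkynyl adduct F1. MeOTf converts this into racemic 4-{[5-(benzyloxy)-2,3-dimethoxyphenoxy]ethynyl}-2,3,4-trimethoxycyclobut-2-en-1-one F2. Lindlar semihydrogenation (H2, Pd/CaCO3 poisoned with Pb(OAc)2, quinoline, EtOAc) then gives the (Z)-alkenylcyclobutenone F3. Thermolysis of F3 in p-xylene at 140 °C should pass through the (3Z,5Z)-dienylketene F4 and the same dienone 18 to phenol 19, since the alkene geometry is erased on aromatisation; the ring-forming C1–C2 bond is unchanged.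

Step 11. Oxidative addition of the electron-rich, doubly ortho-substituted aryl iodide to copper may be slow, so conversion may stall and the iodide may be reduced. The fallback sets out from 24 and comes back at 26, with the polarity of the coupling reversed. Phenol 24 is converted with Tf2O and pyridine in CH2Cl2 into the aryl triflate 3-{2-[3,5-dimethoxy-4-(3,4,5-trimethoxyphenoxy)phenoxy]-3,4,5-trimethoxyphenoxy}-4,5-dimethoxyphenyl trifluoromethanesulfonate F5. A palladium-catalysed Buchwald–Hartwig C–O coupling (Pd(OAc)2, t-BuXPhos, K3PO4, toluene, 100 °C) of F5 with commercial 2,4,6-trimethoxyphenol (COc1cc(OC)c(O)c(OC)c1) then gives 26. The hindered partner is now the nucleophile and the ring B carbon, which has no ortho substituent, is the electrophile.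

Step 12. Cleavage of the thirteen methyl ethers may be incomplete, and the electron-rich polyphenol may be oxidised by air during isolation. The fallback sets out from 26 and comes back at 27 by capture and release. The crude product of the BBr3 treatment is not purified but acetylated at once (Ac2O, pyridine, DMAP, rt) to the tridecaacetate F6. F6 is stable to air, can be chromatographed on silica, and can be separated from partly methylated material, which is returned to BBr3. Acidic methanolysis of pure F6 (AcCl in degassed MeOH, rt, argon) then releases 27 without exposing the phenolate to base or air.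

**Further compounds**

F1 | step 6 | racemic lithium 1-{[5-(benzyloxy)-2,3-dimethoxyphenoxy]ethynyl}-2,3-dimethoxy-4-oxocyclobut-2-en-1-olate | COC1=C(OC)C([O-])(C#COc2cc(OCc3ccccc3)cc(OC)c2OC)C1=O.[Li+]
F2 | step 6 | racemic 4-{[5-(benzyloxy)-2,3-dimethoxyphenoxy]ethynyl}-2,3,4-trimethoxycyclobut-2-en-1-one | COC1=C(OC)C(OC)(C#COc2cc(OCc3ccccc3)cc(OC)c2OC)C1=O
F3 | step 6 | racemic (Z)-4-{2-[5-(benzyloxy)-2,3-dimethoxyphenoxy]ethenyl}-2,3,4-trimethoxycyclobut-2-en-1-one | COC1=C(OC)C(OC)(/C=C\Oc2cc(OCc3ccccc3)cc(OC)c2OC)C1=O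
F4 | step 6 | (3Z,5Z)-6-[5-(benzyloxy)-2,3-dimethoxyphenoxy]-2,3,4-trimethoxyhexa-1,3,5-trien-1-one | O=C=C(OC)/C(OC)=C(OC)\C=C/Oc1cc(OCc2ccccc2)cc(OC)c1OC
F5 | step 11 | 3-{2-[3,5-dimethoxy-4-(3,4,5-trimethoxyphenoxy)phenoxy]-3,4,5-trimethoxyphenoxy}-4,5-dimethoxyphenyl trifluoromethanesulfonate | COc1cc(Oc2cc(OS(=O)(=O)C(F)(F)F)cc(OC)c2OC)c(Oc2cc(OC)c(Oc3cc(OC)c(OC)c(OC)c3)c(OC)c2)c(OC)c1OC
F6 | step 12 | tridecaacetate of 27 | CC(=O)Oc1cc(OC(C)=O)c(Oc2cc(OC(C)=O)c(OC(C)=O)c(Oc3cc(OC(C)=O)c(OC(C)=O)c(OC(C)=O)c3Oc3cc(OC(C)=O)c(Oc4cc(OC(C)=O)c(OC(C)=O)c(OC(C)=O)c4)c(OC(C)=O)c3)c2)c(OC(C)=O)c1
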